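**Compound numbering used throughout:** 1 bromanil, 2 dimethoxyquinone, 3 ring B diol, 4 2,5-dibromoanisole, 5 iodoanisole, 6 1,3,5-trimethoxybenzene, 7 hydroxy(tosyloxy)iodoarene (in flask), 8 iodonium tosylate, 9 mono-aryl ether (in flask), 10 hexabromo tetramethyl ether, 11 hexabromo tetraol, 12 octabromo quinone (in flask), 13 target.

## The problem

Target 13 is 2,5-dibromo-3,6-bis(2,3,5-tribromo-4-hydroxyphenoxy)benzene-1,4-diol. Three benzene rings stand in a row, with the central ring B tied to two identical outer rings A and C by two para-disposed diaryl ether oxygens. The molecule is centrosymmetric and has no stereocentre, so the whole task is regiochemical: eight bromines and six oxygens must be placed on eighteen carbons, leaving only the C6' hydrogen of each outer ring. On ring B, C1 and C4 carry the ether oxygens, C2 and C5 the hydroxyls, and C3 and C6 bromine. On each outer ring, C1' is the ether carbon, C2', C3' and C5' carry bromine and C4' the hydroxyl. Each ether bond is crowded, flanked by Br and OH on ring B and by the C2' bromine on the outer ring. The C2/C5 diol of ring B is a hydroquinone that oxidises readily to a quinone, in which the aryloxy groups become displaceable vinylogous esters. The many C–Br bonds rule out palladium- or copper-catalysed ether formation, hydrogenolysis and late organolithium chemistry. The enabling feature is that both ether oxygens can be counted as substituents of ring B. Ring B is then a symmetric 3,6-dibromo-1,2,4,5-tetraoxygenated benzene, a pattern that bromanil (1) delivers by exchange of two para bromides. Rings A and C become identical aryl electrophiles at C1', para to the C4' oxygen, and the C3' bromine, ortho to the C4' hydroxyl, can be added last.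

## Retrosynthesis

**C3'–Br bonds (13 to 11).** The two C3'–Br bonds are removed first, which leads back to hexabromo tetraol 11. C3' is the only open position ortho or para to the C4' hydroxyl, so phenol-directed bromination should find it, whereas C6' is activated only by the weaker ether oxygen. This makes each outer ring a 2,5-dibromo-4-oxygenated aryl group that can be traced to 2,5-dibromoanisole (4). The forward step must tolerate the ring B hydroquinone. It is planned to pass through octabromo quinone 12 in the flask and to end with a reduction to 13.

**O–CH3 bonds (11 to 10).** The four O–CH3 bonds are cut next, giving hexabromo tetramethyl ether 10. Methyl is the smallest oxygen mask, which matters next to the crowded ether bonds. It survives base and trivalent iodine, and it arrives on ring B directly in the step that sets the ring B pattern. The forward reaction is a global Lewis-acid ether cleavage that must spare the diaryl ethers and the C–Br bonds.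

**O–C1' bonds (10 to 3 and 8, key disconnection).** Both O–C1' bonds are cut with the oxygens kept on ring B, giving ring B diol 3 and two equivalents of iodonium tosylate 8. The opposite cut, ring B as the electrophile, would require two of four equivalent C–Br positions of a quinone to be selected by a hindered phenoxide. A copper- or palladium-mediated coupling would have to ignore six aryl bromides. With 3 as nucleophile only two hydroxyls exist, each at a site already fixed. The precursors are one hexasubstituted benzene and one diaryliodonium salt, with no ring to build. The forward step must transfer the dibromoanisyl group and not the trimethoxyphenyl group, twice, through mono-ether 9, at a doubly ortho-substituted phenoxide.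

**Ring B diol (3 to 2 to 1).** Diol 3 is the reduced form of quinone 2. Quinone 2 arises from bromanil 1 by exchange of the C2 and C5 bromides for methoxy. All six ring B substituents therefore come from a commercial compound in two operations. The forward demand is that the exchange stops at two and goes para.

**Iodonium salt (8 to 5 and 6, 5 to 4).** Salt 8 is cut at the iodine–trimethoxyphenyl bond into iodoanisole 5 and 1,3,5-trimethoxybenzene 6, by way of the trivalent iodine species 7. Iodide 5 is cut at its C–I bond to 2,5-dibromoanisole 4. The methoxy group of 4 directs iodine para, to the carbon that becomes C1'. The forward steps are an electrophilic iodination and a one-pot oxidation–arylation at iodine.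

## Roads not taken

**Alternative 1:** Ring B would be made by a Moore ring expansion. The alkynyl cyclobutenone A2, 4-hydroxy-3-(4-methoxyphenoxy)-4-[(4-methoxyphenoxy)ethynyl]cyclobut-2-en-1-one, is heated. It opens to an enynyl ketene and closes to 2,5-bis(4-methoxyphenoxy)-1,4-benzoquinone A1, forming one ring B C–C bond.
- Merits: the 2,5-relationship of the two aryloxy groups and the quinone oxygens follows from the mechanism, and the step is thermal and metal-free.
- Weak points: A1 carries none of the eight bromines. Two would have to be added to ring B and three to each outer ring, and the last one on each outer ring goes meta to the hydroxyl on an already deactivated ring, where stopping cleanly is not assured. A2 also needs a metalated aryl ynol ether, a labile reagent class, added to a squarate-derived dione.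
- Comparison: the chosen plan buys ring B with both bromines and the correct oxygen pattern, and the outer rings with two of their three bromines. It is shorter and leaves one bromination per outer ring, at an unambiguous site. Alternative 1 offers nothing the chosen plan lacks.

**Alternative 2:** Bromanil 1 would be treated with two equivalents of 2,5-dibromo-4-methoxyphenol A4 and base. Addition–elimination at C2 and C5 gives 2,5-dibromo-3,6-bis(2,5-dibromo-4-methoxyphenoxy)-1,4-benzoquinone A3. Reduction, demethylation and bromination would follow.
- Merits: this is the shortest road, about five operations against seven. It needs no hypervalent iodine, and ring B emerges from the reduction with free hydroxyls, so only two methyl ethers need cleaving. In step count and reagent cost it is better than the chosen plan.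
- Weak points: four equivalent bromides are offered to a bulky, weakly nucleophilic ortho-bromophenoxide, and exactly two para ones must react. Tri- and tetra-aryloxy quinones and the 2,6-isomer are the natural by-products. Bromanil is a strong electron acceptor and a para-methoxyphenoxide a good donor, so electron transfer competes. A3 is a vinylogous aryl ester whose aryloxy groups can exchange under the reaction conditions.
- Comparison: the chosen plan sets the ring B pattern with small methoxide. It then forms the ethers at the reduced, non-electrophilic oxidation level, where each oxygen can be arylated only once and only at its fixed position. This alternative is kept as the fallback for the key step.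

**Alternative 3:** Two molecules of 3-(2,5-dibromo-4-methoxyphenoxy)-2-oxopropanal A6 would be condensed head to tail under acid. Each aryloxy-bearing CH2 adds to the aldehyde of the other, closing ring B as 2,5-bis(2,5-dibromo-4-methoxyphenoxy)-1,4-benzoquinone A5.
- Merits: the dimerisation mirrors the symmetry of the target, and the outer rings arrive with two bromines each.
- Weak points: A6 is an α-oxoaldehyde prone to hydration and oligomerisation. The double aldol must beat head-to-head condensation and polymer formation. A5 still lacks both ring B bromines, which would have to be introduced on the quinone in the presence of two anisole rings.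
- Comparison: this route builds from acyclic material a ring that is commercially available fully substituted. The chosen plan forms only the two C–O bonds that cannot be bought.

Key step: step 5

## Route

Remark on the chemistry: the target has no stereocentre, so no configuration is set anywhere. Ring B of tetraol 11 is a hydroquinone and is assumed to be oxidised by bromine faster than the outer rings are brominated. Step 7 is therefore planned with three equivalents of Br2 and a reductive finish.

Step 1
Reactants: 1 bromanil (2,3,5,6-tetrabromocyclohexa-2,5-diene-1,4-dione)
Product: 2 2,5-dibromo-3,6-dimethoxycyclohexa-2,5-diene-1,4-dione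
Conditions: NaOMe (2.0 equiv), MeOH, 0 °C to rt
Reagents that add atoms: NaOMe, [Na+].[O-]C
Why: Twofold addition–elimination (vinylogous acyl substitution) on a tetrahaloquinone; the first methoxy group deactivates, as a vinylogous ester, the carbonyl conjugated with it, so the second methoxide should enter at the para carbon and the exchange should stop at the 2,5-dimethoxy stage with two equivalents.

Step 2
Reactants: 2 2,5-dibromo-3,6-dimethoxycyclohexa-2,5-diene-1,4-dione
Product: 3 2,5-dibromo-3,6-dimethoxybenzene-1,4-diol
Conditions: Na2S2O4, EtOAc/H2O, rt, Ar
Reagents that add atoms: none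
Why: Dithionite reduction of a quinone to its hydroquinone; C–Br and O–Me bonds are not touched, and the diol is used at once because it is air-sensitive.

Step 3
Reactants: 4 2,5-dibromoanisole (1,4-dibromo-2-methoxybenzene)
Product: 5 1,4-dibromo-2-iodo-5-methoxybenzene
Conditions: NIS (1.1 equiv), TFA, MeCN, rt
Reagents that add atoms: N-iodosuccinimide, O=C1CCC(=O)N1I
Why: Electrophilic aromatic iodination with acid-activated NIS; the methoxy group directs para, and the ortho position is more hindered, lying between OMe and Br.

Step 4
Reactants: 5 1,4-dibromo-2-iodo-5-methoxybenzene; 6 1,3,5-trimethoxybenzene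
Product: 8 (2,5-dibromo-4-methoxyphenyl)(2,4,6-trimethoxyphenyl)iodonium tosylate, via hydroxy(tosyloxy)iodoarene 7 (not isolated)
Conditions: mCPBA (1.1 equiv), TsOH·H2O (1.05 equiv), MeCN, 70 °C; then 6 (1.05 equiv), 70 °C; Et2O trituration
Reagents that add atoms: p-toluenesulfonic acid monohydrate, Cc1ccc(S(=O)(=O)O)cc1.O; mCPBA, O=C(OO)c1cccc(Cl)c1 (its oxygen is held only by intermediate 7 and leaves as water)
Why: One-pot oxidation of an aryl iodide to a Koser-type trivalent iodine tosylate, followed by electrophilic aromatic substitution on the very electron-rich trimethoxybenzene, a standard route to aryl(trimethoxyphenyl)iodonium tosylates; the salt should precipitate on adding ether.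

Step 5
Reactants: 3 2,5-dibromo-3,6-dimethoxybenzene-1,4-diol; 8 (2,5-dibromo-4-methoxyphenyl)(2,4,6-trimethoxyphenyl)iodonium tosylate (2.5 equiv)
Product: 10 1,4-dibromo-2,5-bis(2,5-dibromo-4-methoxyphenoxy)-3,6-dimethoxybenzene, via mono-aryl ether phenol 9 (not isolated)
Conditions: K2CO3 (6 equiv), degassed toluene, 60 °C, Ar
Reagents that add atoms: none
Why: The phenoxide of 3 displaces tosylate at trivalent iodine to give a T-shaped aryloxy(diaryl)-λ3-iodane, and ligand coupling between oxygen and the ipso carbon of one aryl group forms the O–C1' bond and releases an aryl iodide. The closest known reaction type is the metal-free O-arylation of hindered phenols with unsymmetrical diaryliodonium salts that carry a trimethoxyphenyl dummy ligand. The step needs chemoselective transfer of the dibromoanisyl group; this is secured because the coupling places negative charge on the ipso carbon and so prefers the less electron-rich aryl group, while the trimethoxyphenyl ring with its three donors stays on iodine, and the C2' bromine adds an ortho effect in the same direction. The sequence then repeats on the second hydroxyl of mono-ether 9, which is no longer a hydroquinone and is less prone to oxidation. No ring is closed and no stereocentre is formed. No transition metal is present, so the six C–Br bonds cannot undergo oxidative addition. The coupling takes place within the coordination sphere of iodine and should therefore tolerate the three ortho substituents around each new ether, where SNAr or copper catalysis would be slow. Exclusion of air is needed because the mono-anion of 3 is an electron-rich hydroquinone.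

Step 6
Reactants: 10 1,4-dibromo-2,5-bis(2,5-dibromo-4-methoxyphenoxy)-3,6-dimethoxybenzene
Product: 11 2,5-dibromo-3,6-bis(2,5-dibromo-4-hydroxyphenoxy)benzene-1,4-diol
Conditions: BBr3 (8 equiv), CH2Cl2, −78 °C to rt; then degassed H2O, Ar
Reagents that add atoms: none
Why: Lewis-acid cleavage of aryl methyl ethers with BBr3, which attacks the methyl carbon and leaves diaryl ethers and aryl bromides intact; the twisted, doubly flanked methoxy groups of ring B are normally cleaved at least as readily as unhindered ones.

Step 7
Reactants: 11 2,5-dibromo-3,6-bis(2,5-dibromo-4-hydroxyphenoxy)benzene-1,4-diol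
Product: 13 2,5-dibromo-3,6-bis(2,3,5-tribromo-4-hydroxyphenoxy)benzene-1,4-diol, via octabromo quinone 12 (not isolated)
Conditions: Br2 (3.0 equiv), AcOH, rt; then aq. Na2S2O4, EtOAc
Reagents that add atoms: bromine, BrBr
Why: One equivalent of bromine oxidises the ring B hydroquinone to the quinone, and two equivalents carry out electrophilic aromatic bromination ortho to each outer hydroxyl at C3', the only open position ortho or para to a free OH. At the quinone stage the ether oxygen is a vinylogous ester oxygen and activates C6' even less, which should protect against over-bromination. Dithionite then returns quinone 12 to the hydroquinone 13.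

## Compound list

1 | bromanil (2,3,5,6-tetrabromocyclohexa-2,5-diene-1,4-dione) | O=C1C(Br)=C(Br)C(=O)C(Br)=C1Br | starting material
2 | 2,5-dibromo-3,6-dimethoxycyclohexa-2,5-diene-1,4-dione | COC1=C(Br)C(=O)C(OC)=C(Br)C1=O | intermediate
3 | 2,5-dibromo-3,6-dimethoxybenzene-1,4-diol | COc1c(O)c(Br)c(OC)c(O)c1Br | intermediate
4 | 2,5-dibromoanisole (1,4-dibromo-2-methoxybenzene) | COc1cc(Br)ccc1Br | starting material
5 | 1,4-dibromo-2-iodo-5-methoxybenzene | COc1cc(Br)c(I)cc1Br | intermediate
6 | 1,3,5-trimethoxybenzene | COc1cc(OC)cc(OC)c1 | starting material
7 | (2,5-dibromo-4-methoxyphenyl)(hydroxy)(tosyloxy)-λ3-iodane | COc1cc(Br)c(I(O)OS(=O)(=O)c2ccc(C)cc2)cc1Br | intermediate (not isolated)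
8 | (2,5-dibromo-4-methoxyphenyl)(2,4,6-trimethoxyphenyl)iodonium tosylate | COc1cc(OC)c([I+]c2cc(Br)c(OC)cc2Br)c(OC)c1.Cc1ccc(S(=O)(=O)[O-])cc1 | intermediate
9 | 2,5-dibromo-4-(2,5-dibromo-4-methoxyphenoxy)-3,6-dimethoxyphenol | COc1c(O)c(Br)c(OC)c(Oc2cc(Br)c(OC)cc2Br)c1Br | intermediate (not isolated)
10 | 1,4-dibromo-2,5-bis(2,5-dibromo-4-methoxyphenoxy)-3,6-dimethoxybenzene | COc1cc(Br)c(Oc2c(OC)c(Br)c(Oc3cc(Br)c(OC)cc3Br)c(OC)c2Br)cc1Br | intermediate
11 | 2,5-dibromo-3,6-bis(2,5-dibromo-4-hydroxyphenoxy)benzene-1,4-diol | Oc1cc(Br)c(Oc2c(O)c(Br)c(Oc3cc(Br)c(O)cc3Br)c(O)c2Br)cc1Br | intermediate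
12 | 2,5-dibromo-3,6-bis(2,3,5-tribromo-4-hydroxyphenoxy)cyclohexa-2,5-diene-1,4-dione | O=C1C(Br)=C(Oc2cc(Br)c(O)c(Br)c2Br)C(=O)C(Br)=C1Oc1cc(Br)c(O)c(Br)c1Br | intermediate (not isolated)
13 | 2,5-dibromo-3,6-bis(2,3,5-tribromo-4-hydroxyphenoxy)benzene-1,4-diol | Oc1c(Br)cc(Oc2c(O)c(Br)c(Oc3cc(Br)c(O)c(Br)c3Br)c(O)c2Br)c(Br)c1Br | target

## Step count and risks

Total step count: 7. Longest linear sequence: 5 steps (steps 1, 2, 5, 6, 7, or equally steps 3, 4, 5, 6, 7).

**Step 5 (key step).** The main danger is electron transfer from the hydroquinone mono-anion of 3 to trivalent iodine. This would reoxidise ring B and fragment the salt without forming the ether. Two lesser risks are stalling after the first arylation, because the phenoxide of 9 is more crowded, and partial transfer of the trimethoxyphenyl group.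

The fallback reverses the polarity and sets out from iodide 5 and bromanil 1:
- Iodine–magnesium exchange on 5 (iPrMgCl·LiCl, THF, −40 °C), a B(OMe)3 quench and hydrolysis should give (2,5-dibromo-4-methoxyphenyl)boronic acid F1.
- H2O2/NaOH should convert F1 into 2,5-dibromo-4-methoxyphenol F2.
- Two equivalents of F2 with K2CO3 in MeCN should displace the two para bromides of 1, giving 2,5-dibromo-3,6-bis(2,5-dibromo-4-methoxyphenoxy)cyclohexa-2,5-diene-1,4-dione F3.
- Na2S2O4 should reduce F3 to 2,5-dibromo-3,6-bis(2,5-dibromo-4-methoxyphenoxy)benzene-1,4-diol F4.
- BBr3 on F4 cleaves the two outer methyl ethers, and the route is rejoined at tetraol 11.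

**Step 7.** Over-bromination at C6' may occur while excess bromine is present. An aryloxy group may also be lost from the electrophilic quinone 12 to water or bromide before the reduction.

The fallback removes ring B from the redox question. It sets out from tetramethyl ether 10, whose ring B cannot be oxidised. Br2 in AcOH with warming should brominate ortho to the outer methoxy group, the stronger donor, to give 1,4-dibromo-2,5-dimethoxy-3,6-bis(2,3,5-tribromo-4-methoxyphenoxy)benzene F5. BBr3 then cleaves all four methyl ethers and the route is rejoined at target 13. This fallback depends on methoxy outranking the aryloxy oxygen as a director.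

**Step 4.** The Koser-type intermediate 7 from the electron-rich iodoanisole 5 may arylate a second anisole ring or decompose at 70 °C. Residual peracid may oxidise trimethoxybenzene 6.

The fallback separates oxidation and coupling and avoids strong acid, setting out from 5:
- NaBO3·4H2O in AcOH at 45 °C should give 1,4-dibromo-2-(diacetoxy-λ3-iodanyl)-5-methoxybenzene F6, which is isolated.
- F6 is coupled with 6 in 2,2,2-trifluoroethanol at rt to give (2,5-dibromo-4-methoxyphenyl)(2,4,6-trimethoxyphenyl)iodonium acetate F7.
- Anion exchange with TsOH·H2O rejoins the route at salt 8.

**Step 6.** The ring B hydroquinone of 11 may be partly oxidised by air during work-up and purification. The result would be a mixture of two oxidation levels that is hard to handle.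

The fallback carries the material at the quinone level on purpose, setting out from 10. After the BBr3 cleavage the crude product is oxidised with DDQ (1 equiv, dioxane, rt). This should give 2,5-dibromo-3,6-bis(2,5-dibromo-4-hydroxyphenoxy)cyclohexa-2,5-diene-1,4-dione F8, a quinone that can be purified in air. F8 is brominated with two equivalents of Br2 in AcOH, which rejoins the route at quinone 12. Na2S2O4 then gives 13.

## Further compounds

F1 | step 5 | (2,5-dibromo-4-methoxyphenyl)boronic acid | COc1cc(Br)c(B(O)O)cc1Br
F2 | step 5 | 2,5-dibromo-4-methoxyphenol | COc1cc(Br)c(O)cc1Br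
F3 | step 5 | 2,5-dibromo-3,6-bis(2,5-dibromo-4-methoxyphenoxy)cyclohexa-2,5-diene-1,4-dione | COc1cc(Br)c(OC2=C(Br)C(=O)C(Oc3cc(Br)c(OC)cc3Br)=C(Br)C2=O)cc1Br
F4 | step 5 | 2,5-dibromo-3,6-bis(2,5-dibromo-4-methoxyphenoxy)benzene-1,4-diol | COc1cc(Br)c(Oc2c(O)c(Br)c(Oc3cc(Br)c(OC)cc3Br)c(O)c2Br)cc1Br
F5 | step 7 | 1,4-dibromo-2,5-dimethoxy-3,6-bis(2,3,5-tribromo-4-methoxyphenoxy)benzene | COc1c(Br)cc(Oc2c(OC)c(Br)c(Oc3cc(Br)c(OC)c(Br)c3Br)c(OC)c2Br)c(Br)c1Br
F6 | step 4 | 1,4-dibromo-2-(diacetoxy-λ3-iodanyl)-5-methoxybenzene | COc1cc(Br)c(I(OC(C)=O)OC(C)=O)cc1Br
F7 | step 4 | (2,5-dibromo-4-methoxyphenyl)(2,4,6-trimethoxyphenyl)iodonium acetate | COc1cc(OC)c([I+]c2cc(Br)c(OC)cc2Br)c(OC)c1.CC(=O)[O-]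
F8 | step 6 | 2,5-dibromo-3,6-bis(2,5-dibromo-4-hydroxyphenoxy)cyclohexa-2,5-diene-1,4-dione | O=C1C(Br)=C(Oc2cc(Br)c(O)cc2Br)C(=O)C(Br)=C1Oc1cc(Br)c(O)cc1Br
A1 | alternative 1 | 2,5-bis(4-methoxyphenoxy)-1,4-benzoquinone | COc1ccc(OC2=CC(=O)C(Oc3ccc(OC)cc3)=CC2=O)cc1
A2 | alternative 1 | 4-hydroxy-3-(4-methoxyphenoxy)-4-[(4-methoxyphenoxy)ethynyl]cyclobut-2-en-1-one | COc1ccc(OC#CC2(O)C(Oc3ccc(OC)cc3)=CC2=O)cc1
A3 | alternative 2 | 2,5-dibromo-3,6-bis(2,5-dibromo-4-methoxyphenoxy)-1,4-benzoquinone | COc1cc(Br)c(OC2=C(Br)C(=O)C(Oc3cc(Br)c(OC)cc3Br)=C(Br)C2=O)cc1Br
A4 | alternative 2 | 2,5-dibromo-4-methoxyphenol | COc1cc(Br)c(O)cc1Br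
A5 | alternative 3 | 2,5-bis(2,5-dibromo-4-methoxyphenoxy)-1,4-benzoquinone | COc1cc(Br)c(OC2=CC(=O)C(Oc3cc(Br)c(OC)cc3Br)=CC2=O)cc1Br
A6 | alternative 3 | 3-(2,5-dibromo-4-methoxyphenoxy)-2-oxopropanal | COc1cc(Br)c(OCC(=O)C=O)cc1Br
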